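**Retrosynthetic overview**
1. The target is the monoacetate of the C2-symmetric anti-diol (3S,5S)-1,7-diarylheptane-3,5-diol. Its two hydroxyls are homotopic, so one acetate goes on without site selection (opening of a cyclic orthoacetate), and any later 1,3-acyl shift is degenerate.
2. Key disconnection: C3–C4 and C4–C5 are cut together. This gives a one-carbon linchpin, CH2(Bpin)2, and two copies of one chiral α-oxy carbanion, ArCH2CH2CH(Li)OC(O)Ar'.
3. This carbanion is a d1 synthon, the alcohol-level counterpart of an acyl anion. The carbinol carbon, normally the electrophilic aldehyde carbon of an aldol, acts as the nucleophile and is joined to the equally nucleophilic C–B carbon through a boronate 1,2-shift. Each bond sets one stereocentre under (+)-sparteine control, and C–B oxidation then gives the C–O bonds.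
4. The carbanion precursor comes in two steps from dihydroconiferyl alcohol (hindered benzoate on the alcohol, TIPS on the phenol).
5. Rings: none is built. Both arenes are bought, and the only ring formed is the transient 1,3-dioxane orthoester of the last step.

Assumption: a sequence run without work-up or isolation between its stages counts as one step, and its intermediates are numbered and marked as not isolated.

**Route**

Step 1
Reactants: 1 dihydroconiferyl alcohol [4-(3-hydroxypropyl)-2-methoxyphenol]; 2 2,4,6-triisopropylbenzoic acid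
Product: 3 3-(4-hydroxy-3-methoxyphenyl)propyl 2,4,6-triisopropylbenzoate
Conditions: PPh3, DIAD, THF, 0 °C to rt
Reagents that add atoms: 2,4,6-triisopropylbenzoic acid (2), CC(C)c1cc(C(C)C)c(C(=O)O)c(C(C)C)c1
Why: Mitsunobu esterification, in which the primary alcohol is activated as its alkoxyphosphonium ion and displaced by the carboxylate (pKa about 4 against about 10 for the guaiacol OH), so the phenol stays free and no stereocentre is involved.

Step 2
Reactants: 3 3-(4-hydroxy-3-methoxyphenyl)propyl 2,4,6-triisopropylbenzoate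
Product: 4 3-[3-methoxy-4-(triisopropylsilyloxy)phenyl]propyl 2,4,6-triisopropylbenzoate
Conditions: TIPSCl, imidazole, DMF, rt
Reagents that add atoms: triisopropylsilyl chloride, CC(C)[Si](Cl)(C(C)C)C(C)C
Why: Imidazole-promoted silyl ether formation at the only remaining OH, where the bulky aryl TIPS ether removes the acidic proton, survives s-BuLi at −78 °C and is a poor director for ortho-lithiation.

Step 3
Reactants: 4 3-[3-methoxy-4-(triisopropylsilyloxy)phenyl]propyl 2,4,6-triisopropylbenzoate (two molecules enter the product); 5 bis(pinacolato)diborylmethane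
Product: 11 (3S,5S)-1,7-bis[3-methoxy-4-(triisopropylsilyloxy)phenyl]heptane-3,5-diol, via lithiated benzoate 6 (not isolated), via first boronate complex 7 (not isolated), via 1,2-bis(boronic ester) 8 (not isolated), via second boronate complex 9 (not isolated), via 1,3-bis(boronic ester) 10 (not isolated)
Conditions: 4 (1.3 equiv), s-BuLi, (+)-sparteine, Et2O, −78 °C, 5 h, then 5 (1.0 equiv), −78 °C to 35 °C; solution cannulated into a second batch of 6 (1.5 equiv, made the same way), −78 °C to 35 °C; then NaBO3·4H2O, THF/H2O, rt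
Reagents that add atoms: bis(pinacolato)diborylmethane (5), CC1(C)OB(CB2OC(C)(C)C(C)(C)O2)OC1(C)C; sodium perborate (NaBO3·4H2O, drawn as its dimeric anion), [Na+].[Na+].O[B-]1(O)OO[B-](O)(O)OO1
Why: Hoppe deprotonation with s-BuLi/(+)-sparteine removes the pro-R hydrogen to give the configurationally stable (R)-α-oxy carbanion 6, which adds to boron with retention and then undergoes a Matteson-type 1,2-metallate shift with inversion (lithiation–borylation), first on 5 (the bulky ligated carbenoid stops at mono-homologation) and then at the less hindered primary boron of 8, so two formally nucleophilic carbons (C–Li and C–B) are joined twice, both stereocentres are reagent-controlled and become (S,S) after stereoretentive C–B oxidation, and using the same carbenoid twice (Horeau amplification, er 97:3 gives about 94:6 anti:syn and above 99% ee) diverts the minor enantiomer into the separable meso syn-diol.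

Step 4
Reactants: 11 (3S,5S)-1,7-bis[3-methoxy-4-(triisopropylsilyloxy)phenyl]heptane-3,5-diol
Product: 14 (3S,5S)-5-hydroxy-1,7-bis(4-hydroxy-3-methoxyphenyl)heptan-3-yl acetate (target), via cyclic orthoacetate 12 (not isolated), via bis-TIPS monoacetate 13 (not isolated)
Conditions: MeC(OMe)3, CSA (5 mol%), CH2Cl2, rt; H2O (10 equiv), rt; then TBAF/AcOH (1:1, 2.5 equiv), THF, 0 °C
Reagents that add atoms: trimethyl orthoacetate, COC(C)(OC)OC; water, O
Why: Acid-catalysed orthoester exchange ties the two homotopic hydroxyls into the 2-methoxy-2-methyl-1,3-dioxane 12, whose hydrolysis through the dioxanylium ion can release only one acetate and one free hydroxyl (orthoester monoacylation of a diol, no C–O bond at a stereocentre is broken), and acetic-acid-buffered fluoride then cleaves only the two aryl Si–O bonds (fluoride desilylation) without touching the acetate.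

**Compound list**
1 | dihydroconiferyl alcohol, 4-(3-hydroxypropyl)-2-methoxyphenol | COc1cc(CCCO)ccc1O | starting material
2 | 2,4,6-triisopropylbenzoic acid | CC(C)c1cc(C(C)C)c(C(=O)O)c(C(C)C)c1 | starting material
3 | 3-(4-hydroxy-3-methoxyphenyl)propyl 2,4,6-triisopropylbenzoate | COc1cc(CCCOC(=O)c2c(C(C)C)cc(C(C)C)cc2C(C)C)ccc1O | intermediate
4 | 3-[3-methoxy-4-(triisopropylsilyloxy)phenyl]propyl 2,4,6-triisopropylbenzoate | COc1cc(CCCOC(=O)c2c(C(C)C)cc(C(C)C)cc2C(C)C)ccc1O[Si](C(C)C)(C(C)C)C(C)C | intermediate
5 | bis(pinacolato)diborylmethane, 2,2'-methylenebis(4,4,5,5-tetramethyl-1,3,2-dioxaborolane) | CC1(C)OB(CB2OC(C)(C)C(C)(C)O2)OC1(C)C | starting material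
6 | (R)-1-lithio-3-[3-methoxy-4-(triisopropylsilyloxy)phenyl]propyl 2,4,6-triisopropylbenzoate, (+)-sparteine-ligated (ligand not drawn) | COc1cc(CC[C@@H]([Li])OC(=O)c2c(C(C)C)cc(C(C)C)cc2C(C)C)ccc1O[Si](C(C)C)(C(C)C)C(C)C | intermediate
7 | lithium boronate complex of 6 on one boron of 5, (R) at the O-bearing carbon | [Li+].COc1cc(CC[C@H](OC(=O)c2c(C(C)C)cc(C(C)C)cc2C(C)C)[B-]2(CB3OC(C)(C)C(C)(C)O3)OC(C)(C)C(C)(C)O2)ccc1O[Si](C(C)C)(C(C)C)C(C)C | intermediate
8 | (R)-2,2'-{4-[3-methoxy-4-(triisopropylsilyloxy)phenyl]butane-1,2-diyl}bis(4,4,5,5-tetramethyl-1,3,2-dioxaborolane) | COc1cc(CC[C@H](B2OC(C)(C)C(C)(C)O2)CB2OC(C)(C)C(C)(C)O2)ccc1O[Si](C(C)C)(C(C)C)C(C)C | intermediate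
9 | lithium boronate complex of 6 on the primary boron of 8, (R) at the O-bearing carbon and (R) at the Bpin-bearing carbon | [Li+].COc1cc(CC[C@H](OC(=O)c2c(C(C)C)cc(C(C)C)cc2C(C)C)[B-]2(C[C@H](CCc3ccc(O[Si](C(C)C)(C(C)C)C(C)C)c(OC)c3)B3OC(C)(C)C(C)(C)O3)OC(C)(C)C(C)(C)O2)ccc1O[Si](C(C)C)(C(C)C)C(C)C | intermediate
10 | (3S,5S)-1,7-bis[3-methoxy-4-(triisopropylsilyloxy)phenyl]heptane-3,5-diyl bis(pinacol boronate) | COc1cc(CC[C@H](B2OC(C)(C)C(C)(C)O2)C[C@H](CCc2ccc(O[Si](C(C)C)(C(C)C)C(C)C)c(OC)c2)B2OC(C)(C)C(C)(C)O2)ccc1O[Si](C(C)C)(C(C)C)C(C)C | intermediate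
11 | (3S,5S)-1,7-bis[3-methoxy-4-(triisopropylsilyloxy)phenyl]heptane-3,5-diol (anti, C2-symmetric) | COc1cc(CC[C@H](O)C[C@@H](O)CCc2ccc(O[Si](C(C)C)(C(C)C)C(C)C)c(OC)c2)ccc1O[Si](C(C)C)(C(C)C)C(C)C | intermediate
12 | (4S,6S)-2-methoxy-2-methyl-4,6-bis{2-[3-methoxy-4-(triisopropylsilyloxy)phenyl]ethyl}-1,3-dioxane (C2 of the dioxane is not stereogenic) | COC1(C)O[C@@H](CCc2ccc(O[Si](C(C)C)(C(C)C)C(C)C)c(OC)c2)C[C@H](CCc2ccc(O[Si](C(C)C)(C(C)C)C(C)C)c(OC)c2)O1 | intermediate
13 | (3S,5S)-5-hydroxy-1,7-bis[3-methoxy-4-(triisopropylsilyloxy)phenyl]heptan-3-yl acetate | COc1cc(CC[C@H](O)C[C@H](CCc2ccc(O[Si](C(C)C)(C(C)C)C(C)C)c(OC)c2)OC(C)=O)ccc1O[Si](C(C)C)(C(C)C)C(C)C | intermediate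
14 | (3S,5S)-5-hydroxy-1,7-bis(4-hydroxy-3-methoxyphenyl)heptan-3-yl acetate | COc1cc(CC[C@H](O)C[C@H](CCc2ccc(O)c(OC)c2)OC(C)=O)ccc1O | target

**Totals**
Total step count: 4. Longest linear sequence: 4 (1 → 3 → 4 → 11 → 14).

**Steps most likely to fail, with fallbacks**

Step 3 carries the highest risk. The second, diamine-ligated carbenoid may be too bulky for the β-branched primary boronate 8 in an unpurified stream, or the er of 6 may be lower than expected.
- The fallback sets out from 4. Carbanion 6 is trapped with Me3SnCl (retention) to give (R)-3-[3-methoxy-4-(triisopropylsilyloxy)phenyl]-1-(trimethylstannyl)propyl 2,4,6-triisopropylbenzoate F1.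
- This stannane is purified and its er is checked.
- Tin–lithium exchange (n-BuLi, Et2O, −78 °C, retention) regenerates 6 free of diamine.
- 2.3 equiv of this much smaller carbenoid are treated with 1.0 equiv of 5 in a single charge and warmed. Both borons are then homologated in one operation through 7, 8 and 9.
- The fallback rejoins the route at 10, which is oxidised to 11 as before. It costs one extra step.

Step 4 is next. The anti-diol may form its orthoester slowly because one substituent must sit axial, or some acetate may be lost in the fluoride stage of the one-pot sequence.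
- The fallback sets out from 11. Bu2SnO in refluxing toluene with removal of water gives (4S,6S)-2,2-dibutyl-4,6-bis{2-[3-methoxy-4-(triisopropylsilyloxy)phenyl]ethyl}-1,3,2-dioxastanninane F2.
- AcCl (1.0 equiv, 0 °C) acylates only one Sn–O bond of this acetal.
- Aqueous work-up rejoins the route at 13, now isolated and purified.
- TBAF/AcOH is then run on 13 as a separate operation to give 14. It costs one extra step.

Step 1 is third. The free phenol may compete as a Mitsunobu nucleophile and give aryl alkyl ethers.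
- The fallback sets out from 1 and reverses the order of events. The phenoxide alone is formed (NaH, 1.0 equiv, THF, 0 °C) and silylated with TIPSCl to give 3-[3-methoxy-4-(triisopropylsilyloxy)phenyl]propan-1-ol F3.
- The remaining primary alcohol is acylated with 2,4,6-triisopropylbenzoyl chloride (pyridine, DMAP, CH2Cl2, 40 °C).
- The fallback rejoins the route at 4, bypasses 3 and leaves the step count unchanged.

**Further compounds**
F1 | step 3 | (R)-3-[3-methoxy-4-(triisopropylsilyloxy)phenyl]-1-(trimethylstannyl)propyl 2,4,6-triisopropylbenzoate | COc1cc(CC[C@@H]([Sn](C)(C)C)OC(=O)c2c(C(C)C)cc(C(C)C)cc2C(C)C)ccc1O[Si](C(C)C)(C(C)C)C(C)C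
F2 | step 4 | (4S,6S)-2,2-dibutyl-4,6-bis{2-[3-methoxy-4-(triisopropylsilyloxy)phenyl]ethyl}-1,3,2-dioxastanninane | CCCC[Sn]1(CCCC)O[C@@H](CCc2ccc(O[Si](C(C)C)(C(C)C)C(C)C)c(OC)c2)C[C@H](CCc2ccc(O[Si](C(C)C)(C(C)C)C(C)C)c(OC)c2)O1
F3 | step 1 | 3-[3-methoxy-4-(triisopropylsilyloxy)phenyl]propan-1-ol | COc1cc(CCCO)ccc1O[Si](C(C)C)(C(C)C)C(C)C
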